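In a closed, stirred vessel, gas dissolves as reagent, and a single-handed free catalyst turns a racemate of left-handed substrate and right-handed substrate into products, while a racemization catalyst may swap the hands.

- gamma: left-handed substrate 0.054 M; right-handed substrate 0.054 M; gas 3.5 mM (held); free catalyst 0.92 mM; racemization catalyst 54 µM; the very flask that is asked about, followed so far
- flask: left-handed substrate 0.054 M; gas 3.5 mM (held); free catalyst 0.92 mM; racemization catalyst 54 µM; right-handed substrate 0.054 M; time 8.0 min

gamma run (percent of the left-handed substrate and right-handed substrate together charged)

| time / s | left-handed substrate / % | right-handed substrate / % |
|---|---|---|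
| 10.0 | 49.2 | 49.8 |
| 15.0 | 48.4 | 49.0 |
| 25.0 | 47.0 | 48.5 |
| 40.0 | 46.5 | 47.1 |
| 50.0 | 44.2 | 46.9 |
| 60.0 | 43.5 | 45.7 |

(each reading ± 0.5 percentage points)

- free catalyst is single-handed; left-handed substrate and right-handed substrate are mirror images of each other, charged as a racemate, each of them at the stated concentration
- at the start none of reagent is dissolved
- on the list of suspects stand: reagent + free catalyst + left-handed substrate -> free catalyst + left-handed product; reagent + free catalyst + right-handed substrate -> free catalyst + right-handed product; left-handed substrate + racemization catalyst <-> right-handed substrate + racemization catalyst; racemization catalyst -> spent catalyst; gas <-> reagent; reagent <-> dormant form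
- an excess is the difference of the two amounts in percent of their sum
- an excess is below zero if the other one leads

* part of the left-handed substrate and right-handed substrate charged together that has reacted at 8.0 min
* excess of left-handed product over right-handed product in the product at 8.0 min
* excess of right-handed substrate over left-handed substrate among what is left of the two at 8.0 min

After 60.0 s, the last reading of this flask leaves 87.0% of the left-handed substrate and 91.4% of the right-handed substrate, each of its own charge. The ratio of the logarithms of those fractions is 1.55, a reading with scatter. I call it s, the selectivity factor: the logarithm of the left-handed fraction left over that of the right-handed fraction left.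

Both suspect steps to product use the same reagent and free catalyst, so these cancel in the ratio of the losses. If the swap adds little, I can freeze s and drop the clock: the left-handed fraction equals the right-handed fraction raised to the power s. Where a third of the right-handed substrate is left, this gives c 74.2% and eS 29.3%, and that pair is my own reckoning.

The forecast differs, with c 70%, eP 15% and a lower eS of 21%, and it notes: “The racemization rate is not resolved by the data”.

The flask gives c 77.1%, eP 16.3% and eS 36.2%.

    reagent + free catalyst + left-handed substrate → free catalyst + left-handed product (k = 3100 /M²/s)
    reagent + free catalyst + right-handed substrate → free catalyst + right-handed product (k = 1700 /M²/s)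
    left-handed substrate + racemization catalyst ⇌ right-handed substrate + racemization catalyst, rate k3*[racemization catalyst]*[left-handed substrate] forward; the back reaction follows from the equilibrium constant (k = 73.0 /M/s)
    racemization catalyst → spent catalyst (k = 0.00730 /s)
    gas ⇌ reagent, rate k5*(csat - [reagent]) (kL = 0.0900 /s)
    reagent ⇌ dormant form (K = 6.70, k = 0.00350 /s)

At 8.0 min this flask keeps 31% of its right-handed substrate and 15% of its left-handed substrate, where s gives 16.3%. The neighbour charged with 2.3 × 10⁻⁴ M of free catalyst keeps 63% of its right-handed substrate, so s gives 49.5% of left-handed substrate, and that neighbour holds 48%.

The readings were computed with made-up constants; noise was put on by code.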